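## Retrosynthetic overview

- Ring C (the pyranone) is formed last. The flavone comes from a 2'-hydroxychalcone by I2/DMSO oxidative cyclisation, which makes the O1–C2 bond and then dehydrogenates.
- The chalcone Cα=Cβ bond is cut by a Claisen–Schmidt disconnection into a ring A methyl ketone and a ring B aldehyde.
- The ring A ketone (6-hydroxy-2,3-dimethoxy pattern) comes from a commercial 2-hydroxy-6-methoxy aryl methyl ketone by para-hydroxylation and selective O-methylation.
- The ring B aldehyde comes from commercial, symmetric tetramethoxybenzene by ortho-lithiation and formylation.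
- Rings A and B are bought intact, so only ring C is built.

Assumption: the target has no stereocentre, and ring B is symmetric about the C2–C1' axis, so it has no atropisomers. The "single enantiomer" is therefore the achiral compound as drawn. The only stereo-element on the route is the E double bond of the chalcone.

## Route

Step 1
Reactants: 1 1-(2-hydroxy-6-methoxyphenyl)ethanone (2'-hydroxy-6'-methoxyacetophenone)
Product: 3 1-(3,6-dihydroxy-2-methoxyphenyl)ethanone, via potassium aryl sulfate 2 (not isolated)
Conditions: K2S2O8, aq KOH, 0 °C to rt, 24 h; then aq HCl, 90 °C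
Reagents that add atoms: dipotassium peroxodisulfate (K2S2O8), [K+].[K+].[O-]S(=O)(=O)OOS(=O)(=O)[O-]
Why: In this Elbs persulfate oxidation the phenoxide of 1 attacks a peroxide oxygen through the only carbon para to O−, giving aryl sulfate 2, whose S–O bond is hydrolysed by hot acid to the hydroquinone; no stereocentre is formed.

Step 2
Reactants: 3 1-(3,6-dihydroxy-2-methoxyphenyl)ethanone
Product: 4 1-(6-hydroxy-2,3-dimethoxyphenyl)ethanone
Conditions: MeI (1.05 equiv), K2CO3 (1.1 equiv), acetone, reflux, N2
Reagents that add atoms: iodomethane (MeI), CI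
Why: This is a chemoselective Williamson O-methylation, because the 6-OH is hydrogen-bonded to the acetyl C=O and poorly nucleophilic, so one equivalent of MeI with a weak base alkylates only the free 3-OH.

Step 3
Reactants: 5 1,2,4,5-tetramethoxybenzene
Product: 8 2,3,5,6-tetramethoxybenzaldehyde, via aryllithium 6 (not isolated), via lithium hemiaminal alkoxide 7 (not isolated)
Conditions: n-BuLi (1.05 equiv), TMEDA, THF, 0 °C to rt; DMF, 0 °C to rt; aq HCl
Reagents that add atoms: N,N-dimethylformamide (DMF), CN(C)C=O
Why: In this directed ortho-metalation and Bouveault-type formylation the two ring hydrogens of 5 are equivalent and each sits next to a coordinating OMe, so a single aryllithium 6 forms and adds to DMF to give adduct 7, which collapses to the aldehyde only on acidic quench.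

Step 4
Reactants: 4 1-(6-hydroxy-2,3-dimethoxyphenyl)ethanone; 8 2,3,5,6-tetramethoxybenzaldehyde
Product: 10 (E)-1-(6-hydroxy-2,3-dimethoxyphenyl)-3-(2,3,5,6-tetramethoxyphenyl)prop-2-en-1-one, via racemic aldol adduct 9 (not isolated)
Conditions: KOH (10 equiv), EtOH/H2O, rt, 48 h; then aq HCl to pH 5
Reagents that add atoms: none
Why: In this Claisen–Schmidt crossed aldol condensation only 4 can enolise and only 8 is an aldehyde, and E1cB dehydration of 9 removes its carbinol centre and gives the conjugated, thermodynamically preferred E alkene.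

Step 5
Reactants: 10 (E)-1-(6-hydroxy-2,3-dimethoxyphenyl)-3-(2,3,5,6-tetramethoxyphenyl)prop-2-en-1-one
Product: 12 5,6-dimethoxy-2-(2,3,5,6-tetramethoxyphenyl)-4H-chromen-4-one (5,6,2',3',5',6'-hexamethoxyflavone), via racemic flavanone 11 (not isolated)
Conditions: I2 (10 mol %), DMSO, 130 °C, 2–4 h
Reagents that add atoms: none
Why: In this I2/DMSO oxidative cyclisation of a 2'-hydroxychalcone, oxa-Michael closure of ring C gives flavanone 11, iodine dehydrogenates C2–C3 by α-iodination and loss of HI, and DMSO re-oxidises HI to I2, so the transient C2 centre is erased and the product is achiral.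

## Compound list

1 | 1-(2-hydroxy-6-methoxyphenyl)ethanone | CC(=O)c1c(O)cccc1OC | starting material
2 | potassium 3-acetyl-4-hydroxy-2-methoxyphenyl sulfate | CC(=O)c1c(O)ccc(OS(=O)(=O)[O-])c1OC.[K+] | intermediate
3 | 1-(3,6-dihydroxy-2-methoxyphenyl)ethanone | CC(=O)c1c(O)ccc(O)c1OC | intermediate
4 | 1-(6-hydroxy-2,3-dimethoxyphenyl)ethanone | CC(=O)c1c(O)ccc(OC)c1OC | intermediate
5 | 1,2,4,5-tetramethoxybenzene | COc1cc(OC)c(OC)cc1OC | starting material
6 | (2,3,5,6-tetramethoxyphenyl)lithium | [Li]c1c(OC)c(OC)cc(OC)c1OC | intermediate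
7 | lithium (dimethylamino)(2,3,5,6-tetramethoxyphenyl)methanolate, racemic | [Li+].[O-]C(N(C)C)c1c(OC)c(OC)cc(OC)c1OC | intermediate
8 | 2,3,5,6-tetramethoxybenzaldehyde | O=Cc1c(OC)c(OC)cc(OC)c1OC | intermediate
9 | 3-hydroxy-1-(6-hydroxy-2,3-dimethoxyphenyl)-3-(2,3,5,6-tetramethoxyphenyl)propan-1-one, racemic | COc1ccc(O)c(C(=O)CC(O)c2c(OC)c(OC)cc(OC)c2OC)c1OC | intermediate
10 | (E)-1-(6-hydroxy-2,3-dimethoxyphenyl)-3-(2,3,5,6-tetramethoxyphenyl)prop-2-en-1-one | COc1ccc(O)c(C(=O)/C=C/c2c(OC)c(OC)cc(OC)c2OC)c1OC | intermediate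
11 | 5,6-dimethoxy-2-(2,3,5,6-tetramethoxyphenyl)chroman-4-one, racemic | O=C1CC(c2c(OC)c(OC)cc(OC)c2OC)Oc2ccc(OC)c(OC)c12 | intermediate
12 | 5,6-dimethoxy-2-(2,3,5,6-tetramethoxyphenyl)-4H-chromen-4-one (achiral) | COc1cc(OC)c(OC)c(-c2cc(=O)c3c(OC)c(OC)ccc3o2)c1OC | target

## Step count and risks

Total step count: 5.
Longest linear sequence: 4 steps (1 → 3 → 4 → 10 → 12). The ring B branch (5 → 8) joins at step 4.

**Step 1 (Elbs oxidation).** Conversions are typically modest, about 30–45 %, with tarry by-products, although unreacted 1 can be recovered. The fallback sets out from 1 and comes back at 4, so it also replaces step 2.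
- Compound 1 is oxidised with PhI(OAc)2 (2.2 equiv) in MeOH at 0 °C to rt. This two-electron dearomatising oxidation with a hypervalent iodine reagent places two methoxy groups on the para carbon. It gives the quinone monoketal 2-acetyl-3,4,4-trimethoxycyclohexa-2,5-dien-1-one F1.
- Zn dust in AcOH at rt then reduces the dienone. It re-aromatises with loss of one methoxy group and gives 4 directly.

**Step 4 (Claisen–Schmidt condensation).** Both partners are di-ortho-substituted and electron rich, and the phenoxide of 4 enolises reluctantly, so the condensation may stall. The fallback replaces the aldol C–C bond formation with an acylation. It sets out from 5 (through aryllithium 6) and from 4, and comes back at 12, so it bypasses steps 4 and 5.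
- Aryllithium 6 is quenched with CO2 instead of DMF and acidified, giving 2,3,5,6-tetramethoxybenzoic acid F2.
- (COCl)2 with catalytic DMF in CH2Cl2 converts it into 2,3,5,6-tetramethoxybenzoyl chloride F3.
- Ketone 4 is deprotonated with LiHMDS (4 equiv, THF, −78 to −10 °C) to dilithium 2-(1-oxidoethenyl)-3,4-dimethoxyphenolate F4.
- This dianion is C-acylated by F3 at −78 °C to rt, giving 1-(6-hydroxy-2,3-dimethoxyphenyl)-3-(2,3,5,6-tetramethoxyphenyl)propane-1,3-dione F5.
- Cyclodehydration with 0.5 % H2SO4 in AcOH at 100 °C closes ring C and gives 12.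

**Step 5 (I2/DMSO oxidative cyclisation).** There are three concerns. The bulky 2,6-dimethoxyaryl group slows closure at Cβ. HI at 130 °C can cleave the peri 5-OMe. The electron-rich rings can be iodinated. The fallback sets out from 10 and comes back at 12, and it separates ring closure from oxidation.
- Compound 10 is isomerised with NaOAc in refluxing EtOH, and flavanone 11 is isolated.
- Soft enolisation with TMSOTf/Et3N in CH2Cl2 at 0 °C gives racemic 5,6-dimethoxy-2-(2,3,5,6-tetramethoxyphenyl)-4-(trimethylsilyloxy)-2H-chromene F6.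
- Saegusa–Ito oxidation with Pd(OAc)2 (1.0 equiv, MeCN, rt to 40 °C) removes the C2–H by β-hydride elimination. It delivers 12 under neutral, halogen-free conditions and leaves zerovalent palladium.

## Further compounds

F1 | step 1 | 2-acetyl-3,4,4-trimethoxycyclohexa-2,5-dien-1-one | CC(=O)C1=C(OC)C(OC)(OC)C=CC1=O
F2 | step 4 | 2,3,5,6-tetramethoxybenzoic acid | OC(=O)c1c(OC)c(OC)cc(OC)c1OC
F3 | step 4 | 2,3,5,6-tetramethoxybenzoyl chloride | ClC(=O)c1c(OC)c(OC)cc(OC)c1OC
F4 | step 4 | dilithium 2-(1-oxidoethenyl)-3,4-dimethoxyphenolate | [Li+].[Li+].C=C([O-])c1c([O-])ccc(OC)c1OC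
F5 | step 4 | 1-(6-hydroxy-2,3-dimethoxyphenyl)-3-(2,3,5,6-tetramethoxyphenyl)propane-1,3-dione | COc1ccc(O)c(C(=O)CC(=O)c2c(OC)c(OC)cc(OC)c2OC)c1OC
F6 | step 5 | 5,6-dimethoxy-2-(2,3,5,6-tetramethoxyphenyl)-4-(trimethylsilyloxy)-2H-chromene, racemic | C[Si](C)(C)OC1=CC(c2c(OC)c(OC)cc(OC)c2OC)Oc2ccc(OC)c(OC)c12
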